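(The constants are made up, and the outcome is calculated.)

A one-step world has a single clock, but this flask has several, and the ledger below asks which of them counts the moles.

    starting material + free catalyst → catalyst intermediate A (k1 = 28400 M⁻¹ min⁻¹)
    catalyst intermediate A ⇌ catalyst intermediate B (K2 = 0.51, k2 = 227 min⁻¹)
    catalyst intermediate B → free catalyst + product (k3 = 3950 min⁻¹)
    solid substrate ⇌ starting material, rate k4*(cs4 - [starting material]) while solid is left; crystals form when [starting material] > cs4 (cs4 = 0.061 M, k4 = 0.107 min⁻¹)
    catalyst intermediate A → spent catalyst (k5 = 0.115 min⁻¹)

solid substrate 0.15 M; free catalyst 0.38 mM; time 15 min

* product at 15 min, in percent of the solid substrate charged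
* concentration of starting material in solution at 15 min, in percent of saturation

My own reckoning follows the solid substrate, charged at 0.15 M. In the flask, the dissolution lifetime is 9.35 min, and dissolved starting material has a half-life of 0.064 min by step 1 alone with the catalyst as charged, far shorter than that lifetime, so [starting material] should stay far below 0.061 M and step 4 should run close to its full rate of 0.00653 M min⁻¹. Step 2, taken forward with the full catalyst charge as catalyst intermediate A, carries 0.0863 M min⁻¹, which is more than that feed, so dissolution should be the rate-limiting step. The charge divided by the full feed is 23.0 min, the emptying time.

The first entry is the dissolved part: by 15 min the solid should have given up 0.0979 M, or 65.2 % of the charge, and 0.0521 M should stay undissolved. The second is the solution, where pickup by step 1 balances the feed, with free catalyst taken as charged. That puts [starting material] at 0.605 mM, which is 0.991 % of saturation. The third is the catalyst, which holds at most 0.38 mM. With that most entered, the remainder is product, 64.6 % of the charge, and the books close.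

The forecast gives 64 % (range 62.5 % to 65 %) and 1.3 % (range 1.1 % to 1.5 %), holding that “dissolution limits the run”. Its saturation figure stands above mine.

The flask gives 63.9 % and 1.27 %, both inside the forecast's ranges. My saturation figure lies below the flask's, and free catalyst stands at 77.1 % of its charge, with spent catalyst at 14.2 %. The run is unfinished at 15 min: 36 % of the charge is still there, solid or dissolved, against 34.8 % by the emptying time of 23.0 min. For the neighbouring flask, with all amounts held and read at 6.0 min, the same emptying time reckons 26.1 % of the charge dissolved, and that flask shows 25.3 % product.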